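**Assumption:** only substrates, intermediates and products carry numbers (reagents are given by name and SMILES). Atom labels follow trinervitane numbering: six-membered ring C1–C2–C3–C4–C16–C15, five-membered ring C4–C5–C6–C7–C16, eleven-membered ring C1–C14–C13–C12–C11–C10–C9–C8–C7–C16–C15; C17 = CH2 on C15, C18/C19/C20 = methyls on C4/C8/C12.

## Retrosynthetic overview

1. Target ⇐ methylenation of the C15 ketone and reagent-controlled reduction of the C13 enone in a macrocyclic 13,15-diketone.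
2. Key step: the eleven-membered ring is closed by an intramolecular Stetter reaction. The acyl anion at C13 (from the enal) adds to C14 of an exocyclic enone; both carbons are electrophilic by nature. C1 is set in the same step.
3. Seco precursor ⇐ vinylogous Mukaiyama aldol (C9–C10, Felkin) on a hydrindanone aldehyde; C14 comes from formaldehyde.
4. cis-Hydrindanone ⇐ 5-exo oxidative radical cyclisation (C16–C7) of the silyl enol ether obtained by anti conjugate addition of a homoprenyl Grignard to (S)-4-silyloxy-3-methylcyclohexenone (C3, C4).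
5. Ring order: six-membered (from an arene) → five-membered → eleven-membered.

## Route

**Step 1**
Reactants: 1 4-methoxy-2-methylphenol
Product: 2 4,4-dimethoxy-2-methylcyclohexa-2,5-dien-1-one
Conditions: PhI(OAc)2, MeOH, 0 °C
Reagents that add atoms: methanol, CO
Why: Oxidative dearomatisation of a p-methoxyphenol to the quinone monoketal; the para position is trapped by methanol.

**Step 2**
Reactants: 2 4,4-dimethoxy-2-methylcyclohexa-2,5-dien-1-one
Product: 3 4,4-dimethoxy-2-methylcyclohex-2-en-1-one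
Conditions: H2 (1 atm), RhCl(PPh3)3 (cat.), benzene, rt, stopped at 1 equiv H2
Reagents that add atoms: none
Why: Wilkinson hydrogenation reduces the disubstituted alkene much faster than the methyl-bearing trisubstituted one and avoids the reductive aromatisation seen with Pd.

**Step 3**
Reactants: 3 4,4-dimethoxy-2-methylcyclohex-2-en-1-one
Product: 4 (1S)-4,4-dimethoxy-2-methylcyclohex-2-en-1-ol
Conditions: (R)-Me-CBS (10 mol %), BH3·SMe2, THF, −20 °C
Reagents that add atoms: none
Why: Corey–Bakshi–Shibata reduction of an α-methyl enone; the alkenyl side acts as the large group, so the (R)-catalyst gives the (S)-carbinol (future C3).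

**Step 4**
Reactants: 4 (1S)-4,4-dimethoxy-2-methylcyclohex-2-en-1-ol
Product: 5 tert-butyl{[(1S)-4,4-dimethoxy-2-methylcyclohex-2-en-1-yl]oxy}dimethylsilane
Conditions: TBSCl, imidazole, DMF, rt
Reagents that add atoms: tert-butyldimethylsilyl chloride, CC(C)(C)[Si](C)(C)Cl
Why: Standard silylation; the bulky silyl ether later directs the cuprate anti and cannot be expelled as a γ-leaving group.

**Step 5**
Reactants: 5 tert-butyl{[(1S)-4,4-dimethoxy-2-methylcyclohex-2-en-1-yl]oxy}dimethylsilane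
Product: 6 (4S)-4-[(tert-butyldimethylsilyl)oxy]-3-methylcyclohex-2-en-1-one
Conditions: oxalic acid (cat.), wet SiO2, CH2Cl2, rt
Reagents that add atoms: water, O
Why: Mild ketal hydrolysis unmasks the enone (C15=O, C16=C4) without touching the allylic silyl ether.

**Step 6**
Reactants: 6 (4S)-4-[(tert-butyldimethylsilyl)oxy]-3-methylcyclohex-2-en-1-one; 7 5-bromo-2-methylpent-2-ene
Product: 9 tert-butyl{[(1S,2S)-2-methyl-2-(4-methylpent-3-en-1-yl)-4-(trimethylsilyloxy)cyclohex-3-en-1-yl]oxy}dimethylsilane, via (4-methylpent-3-en-1-yl)magnesium bromide 8 (not isolated)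
Conditions: 7, Mg, THF, rt; then CuBr·SMe2 (10 mol %), TMSCl, DMPU, 6, THF, −78 → −40 °C; Et3N, pentane work-up
Reagents that add atoms: chlorotrimethylsilane, C[Si](C)(C)Cl
Why: TMSCl-accelerated Cu-catalysed conjugate addition; the Grignard enters anti to the adjacent OTBS group and creates the quaternary C4, and the enolate is trapped regiospecifically at C15/C16.

**Step 7**
Reactants: 9 tert-butyl{[(1S,2S)-2-methyl-2-(4-methylpent-3-en-1-yl)-4-(trimethylsilyloxy)cyclohex-3-en-1-yl]oxy}dimethylsilane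
Product: 10 (3R,3aR,7S,7aS)-7-[(tert-butyldimethylsilyl)oxy]-7a-methyl-3-(prop-1-en-2-yl)octahydro-4H-inden-4-one
Conditions: Cu(OTf)2 (2.2 equiv), Cu2O (1.1 equiv), MeCN, 0 °C
Reagents that add atoms: none
Why: Snider-type oxidative radical cyclisation: Cu(II) oxidises the silyl enol ether to the C16 α-keto radical, which closes 5-exo on the prenyl alkene (cis ring fusion; Beckwith–Houk chair transition state places the C7 substituent cis to C15), and Cu(II) oxidative elimination of the tertiary radical gives the isopropenyl group.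

**Step 8**
Reactants: 10 (3R,3aR,7S,7aS)-7-[(tert-butyldimethylsilyl)oxy]-7a-methyl-3-(prop-1-en-2-yl)octahydro-4H-inden-4-one
Product: 12 (1R,3aS,4S,7aR)-3a-methyl-7-oxo-1-(prop-1-en-2-yl)octahydro-1H-inden-4-yl propanoate, via (3R,3aR,7S,7aS)-7-hydroxy-7a-methyl-3-(prop-1-en-2-yl)octahydro-4H-inden-4-one 11 (not isolated)
Conditions: HF·pyridine, THF, 0 °C → rt; then Et3N, (EtCO)2O, DMAP, rt
Reagents that add atoms: propanoic anhydride, CCC(=O)OC(=O)CC
Why: One-pot desilylation and DMAP-catalysed acylation installs the final C3 propanoate early, where the substrate is robust.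

**Step 9**
Reactants: 12 (1R,3aS,4S,7aR)-3a-methyl-7-oxo-1-(prop-1-en-2-yl)octahydro-1H-inden-4-yl propanoate
Product: 13 (1R,3aS,4S,7aR)-1-(3-hydroxyprop-1-en-2-yl)-3a-methyl-7-oxooctahydro-1H-inden-4-yl propanoate
Conditions: SeO2 (0.5 equiv), t-BuOOH, CH2Cl2, rt
Reagents that add atoms: tert-butyl hydroperoxide, CC(C)(C)OO
Why: Sharpless-type catalytic SeO2 allylic oxidation (ene/[2,3]) of the isopropenyl methyl (CH3 reacts before the hindered C7 methine); the oxidised carbon becomes C9 and the old =CH2 becomes C19.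

**Step 10**
Reactants: 13 (1R,3aS,4S,7aR)-1-(3-hydroxyprop-1-en-2-yl)-3a-methyl-7-oxooctahydro-1H-inden-4-yl propanoate
Product: 14 (1S,3aS,4S,7aR)-1-[(2S)-1-hydroxypropan-2-yl]-3a-methyl-7-oxooctahydro-1H-inden-4-yl propanoate
Conditions: H2 (50 bar), [Ir(cod)(PHOX)]BArF (1 mol %, ligand antipode matched to the substrate), CH2Cl2, rt
Reagents that add atoms: none
Why: Catalyst-controlled asymmetric hydrogenation of a 2-substituted allylic alcohol; with H7 eclipsing the C8=CH2 bond (A1,3 strain) hydrogen enters anti to C16, and the matched ligand reinforces this face to give 8S.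

**Step 11**
Reactants: 14 (1S,3aS,4S,7aR)-1-[(2S)-1-hydroxypropan-2-yl]-3a-methyl-7-oxooctahydro-1H-inden-4-yl propanoate
Product: 15 (1S,3aS,4S,7aR)-3a-methyl-7-oxo-1-[(2S)-1-oxopropan-2-yl]octahydro-1H-inden-4-yl propanoate
Conditions: Dess–Martin periodinane, NaHCO3, CH2Cl2, 0 °C; used directly
Reagents that add atoms: none
Why: Buffered Dess–Martin oxidation gives the α-chiral aldehyde without epimerising C8.

**Step 12**
Reactants: 16 (2E)-2-methylbut-2-enal
Product: 17 tert-butyl(dimethyl){[(1E)-2-methylbuta-1,3-dien-1-yl]oxy}silane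
Conditions: TBSOTf, Et3N, CH2Cl2, 0 °C
Reagents that add atoms: tert-butyldimethylsilyl triflate, CC(C)(C)[Si](C)(C)OS(=O)(=O)C(F)(F)F
Why: Soft enolisation at the γ-methyl of tiglic aldehyde gives the silyl dienol ether (C10–C13 plus C20).

**Step 13**
Reactants: 15 (1S,3aS,4S,7aR)-3a-methyl-7-oxo-1-[(2S)-1-oxopropan-2-yl]octahydro-1H-inden-4-yl propanoate; 17 tert-butyl(dimethyl){[(1E)-2-methylbuta-1,3-dien-1-yl]oxy}silane
Product: 18 (1S,3aS,4S,7aR)-1-[(2S,3S,5E)-3-hydroxy-6-methyl-7-oxohept-5-en-2-yl]-3a-methyl-7-oxooctahydro-1H-inden-4-yl propanoate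
Conditions: BF3·OEt2, CH2Cl2/Et2O 9:1, −78 °C; aq. NaHCO3
Reagents that add atoms: none
Why: Vinylogous Mukaiyama aldol: γ-attack of the dienol ether on the BF3-activated aldehyde gives the E-enal, Felkin–Anh addition anti to the ring substituent on C8 sets 9S (8,9-syn), and the hindered ketone does not compete.

**Step 14**
Reactants: 18 (1S,3aS,4S,7aR)-1-[(2S,3S,5E)-3-hydroxy-6-methyl-7-oxohept-5-en-2-yl]-3a-methyl-7-oxooctahydro-1H-inden-4-yl propanoate
Product: 19 (1S,3aS,4S,7aR)-1-[(2S,3S,5E)-3-(acetyloxy)-6-methyl-7-oxohept-5-en-2-yl]-3a-methyl-7-oxooctahydro-1H-inden-4-yl propanoate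
Conditions: Ac2O, pyridine, DMAP (cat.), CH2Cl2, 0 °C
Reagents that add atoms: acetic anhydride, CC(=O)OC(C)=O
Why: Standard acetylation installs the C9 acetate and blocks δ-lactone formation under carbene catalysis.

**Step 15**
Reactants: 19 (1S,3aS,4S,7aR)-1-[(2S,3S,5E)-3-(acetyloxy)-6-methyl-7-oxohept-5-en-2-yl]-3a-methyl-7-oxooctahydro-1H-inden-4-yl propanoate
Product: 21 (1S,3aS,4S,7aR)-1-[(2S,3S,5E)-3-(acetyloxy)-6-methyl-7-oxohept-5-en-2-yl]-3a-methyl-6-methylidene-7-oxooctahydro-1H-inden-4-yl propanoate, via 6-[(N-methylanilino)methyl] Mannich base 20 (not isolated)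
Conditions: (CH2O)n, PhNHMe·CF3CO2H, THF, 65 °C; used directly
Reagents that add atoms: formaldehyde (as paraformaldehyde), C=O
Why: Gras α-methylenation (reversible Mannich reaction, then elimination); only C1 carries two α-hydrogens, so only there can the Mannich base eliminate, and the acidic medium spares the esters and the enal.

**Step 16 (key step)**
Reactants: 21 (1S,3aS,4S,7aR)-1-[(2S,3S,5E)-3-(acetyloxy)-6-methyl-7-oxohept-5-en-2-yl]-3a-methyl-6-methylidene-7-oxooctahydro-1H-inden-4-yl propanoate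
Product: 22 (1S,3S,4S,7S,8S,9S,11E,16R)-9-(acetyloxy)-13,15-dioxo-17-nortrinervit-11-en-3-yl propanoate
Conditions: 2-(pentafluorophenyl)-6,7-dihydro-5H-pyrrolo[2,1-c][1,2,4]triazol-2-ium BF4 (20 mol %), i-Pr2NEt (20 mol %), toluene, 60 °C, syringe-pump addition to 1 mM
Reagents that add atoms: none
Why: Proposed new method: the triazolylidene adds to the hindered 2-methyl enal to give a Breslow intermediate whose acyl-anion carbon C13 attacks the unhindered exocyclic enone terminus C14 (two electrophilic carbons joined; eleven-membered ring favoured by slow addition), and proton transfer from the carbinol OH to the enolate on the tether face (the face of C7) sets C1 with C14 trans to C7; the closest known reactions are triazolium-catalysed intermolecular Stetter reactions of enals and intramolecular Stetter cyclisations to five- to seven-membered rings.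

**Step 17**
Reactants: 22 (1S,3S,4S,7S,8S,9S,11E,16R)-9-(acetyloxy)-13,15-dioxo-17-nortrinervit-11-en-3-yl propanoate
Product: 23 (1R,3S,4S,7S,8S,9S,11E,13R,16R)-9-(acetyloxy)-13-hydroxy-15-oxo-17-nortrinervit-11-en-3-yl propanoate
Conditions: (S)-Me-CBS (1 equiv), catecholborane, toluene/CH2Cl2, −78 °C
Reagents that add atoms: none
Why: CBS reduction: the α-methyl enone (alkenyl = large group) is reduced by the (S)-catalyst to the 13R allylic alcohol, while the ketone flanked by two methines and the esters are untouched at −78 °C.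

**Step 18**
Reactants: 23 (1R,3S,4S,7S,8S,9S,11E,13R,16R)-9-(acetyloxy)-13-hydroxy-15-oxo-17-nortrinervit-11-en-3-yl propanoate
Product: 24 (1R,3S,4S,7R,8S,9S,11E,13R,16S)-9-(acetyloxy)-13-hydroxytrinervita-11,15(17)-dien-3-yl propanoate (CNP0180453.1)
Conditions: Zn, CH2Br2, TiCl4 (pre-formed Lombardo reagent, excess), THF/CH2Cl2, 0 °C → rt
Reagents that add atoms: dibromomethane, BrCBr
Why: Takai–Lombardo methylenation is non-basic, so the epimerisable C1 and C16 are kept, and it tolerates the free hydroxyl and both esters.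

## Compound list

1 | 4-methoxy-2-methylphenol | COc1ccc(O)c(C)c1 | starting material
2 | 4,4-dimethoxy-2-methylcyclohexa-2,5-dien-1-one | COC1(OC)C=CC(=O)C(C)=C1 | intermediate
3 | 4,4-dimethoxy-2-methylcyclohex-2-en-1-one | COC1(OC)CCC(=O)C(C)=C1 | intermediate
4 | (1S)-4,4-dimethoxy-2-methylcyclohex-2-en-1-ol | O[C@H]1CCC(OC)(OC)C=C1C | intermediate
5 | tert-butyl{[(1S)-4,4-dimethoxy-2-methylcyclohex-2-en-1-yl]oxy}dimethylsilane | CC(C)(C)[Si](C)(C)O[C@H]1CCC(OC)(OC)C=C1C | intermediate
6 | (4S)-4-[(tert-butyldimethylsilyl)oxy]-3-methylcyclohex-2-en-1-one | CC(C)(C)[Si](C)(C)O[C@H]1CCC(=O)C=C1C | intermediate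
7 | 5-bromo-2-methylpent-2-ene | CC(C)=CCCBr | starting material
8 | (4-methylpent-3-en-1-yl)magnesium bromide | CC(C)=CCC[Mg]Br | intermediate
9 | tert-butyl{[(1S,2S)-2-methyl-2-(4-methylpent-3-en-1-yl)-4-(trimethylsilyloxy)cyclohex-3-en-1-yl]oxy}dimethylsilane | C[Si](C)(C)OC1=C[C@](C)(CCC=C(C)C)[C@@H](O[Si](C)(C)C(C)(C)C)CC1 | intermediate
10 | (3R,3aR,7S,7aS)-7-[(tert-butyldimethylsilyl)oxy]-7a-methyl-3-(prop-1-en-2-yl)octahydro-4H-inden-4-one | C=C(C)[C@@H]1CC[C@](C)([C@@H](O[Si](C)(C)C(C)(C)C)CC2)[C@@H]1C2=O | intermediate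
11 | (3R,3aR,7S,7aS)-7-hydroxy-7a-methyl-3-(prop-1-en-2-yl)octahydro-4H-inden-4-one | C=C(C)[C@@H]1CC[C@](C)([C@@H](O)CC2)[C@@H]1C2=O | intermediate
12 | (1R,3aS,4S,7aR)-3a-methyl-7-oxo-1-(prop-1-en-2-yl)octahydro-1H-inden-4-yl propanoate | C=C(C)[C@@H]1CC[C@](C)([C@@H](OC(=O)CC)CC2)[C@@H]1C2=O | intermediate
13 | (1R,3aS,4S,7aR)-1-(3-hydroxyprop-1-en-2-yl)-3a-methyl-7-oxooctahydro-1H-inden-4-yl propanoate | C=C(CO)[C@@H]1CC[C@](C)([C@@H](OC(=O)CC)CC2)[C@@H]1C2=O | intermediate
14 | (1S,3aS,4S,7aR)-1-[(2S)-1-hydroxypropan-2-yl]-3a-methyl-7-oxooctahydro-1H-inden-4-yl propanoate | OC[C@@H](C)[C@@H]1CC[C@](C)([C@@H](OC(=O)CC)CC2)[C@@H]1C2=O | intermediate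
15 | (1S,3aS,4S,7aR)-3a-methyl-7-oxo-1-[(2S)-1-oxopropan-2-yl]octahydro-1H-inden-4-yl propanoate | O=C[C@@H](C)[C@@H]1CC[C@](C)([C@@H](OC(=O)CC)CC2)[C@@H]1C2=O | intermediate
16 | (2E)-2-methylbut-2-enal (tiglic aldehyde) | C/C=C(\C)C=O | starting material
17 | tert-butyl(dimethyl){[(1E)-2-methylbuta-1,3-dien-1-yl]oxy}silane | C=C/C(C)=C/O[Si](C)(C)C(C)(C)C | intermediate
18 | (1S,3aS,4S,7aR)-1-[(2S,3S,5E)-3-hydroxy-6-methyl-7-oxohept-5-en-2-yl]-3a-methyl-7-oxooctahydro-1H-inden-4-yl propanoate | O=C/C(C)=C/C[C@H](O)[C@@H](C)[C@@H]1CC[C@](C)([C@@H](OC(=O)CC)CC2)[C@@H]1C2=O | intermediate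
19 | (1S,3aS,4S,7aR)-1-[(2S,3S,5E)-3-(acetyloxy)-6-methyl-7-oxohept-5-en-2-yl]-3a-methyl-7-oxooctahydro-1H-inden-4-yl propanoate | O=C/C(C)=C/C[C@H](OC(C)=O)[C@@H](C)[C@@H]1CC[C@](C)([C@@H](OC(=O)CC)CC2)[C@@H]1C2=O | intermediate
20 | Mannich base of 19: 6-{[methyl(phenyl)amino]methyl} derivative, both epimers at the new centre | O=C/C(C)=C/C[C@H](OC(C)=O)[C@@H](C)[C@@H]1CC[C@](C)([C@@H](OC(=O)CC)CC2CN(C)c3ccccc3)[C@@H]1C2=O | intermediate
21 | (1S,3aS,4S,7aR)-1-[(2S,3S,5E)-3-(acetyloxy)-6-methyl-7-oxohept-5-en-2-yl]-3a-methyl-6-methylidene-7-oxooctahydro-1H-inden-4-yl propanoate | O=C/C(C)=C/C[C@H](OC(C)=O)[C@@H](C)[C@@H]1CC[C@](C)([C@@H](OC(=O)CC)CC2=C)[C@@H]1C2=O | intermediate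
22 | (1S,3S,4S,7S,8S,9S,11E,16R)-9-(acetyloxy)-13,15-dioxo-17-nortrinervit-11-en-3-yl propanoate | O=C1[C@@H]2CC(=O)/C(C)=C/C[C@H](OC(C)=O)[C@@H](C)[C@@H]3CC[C@](C)([C@@H](OC(=O)CC)C2)[C@H]13 | intermediate
23 | (1R,3S,4S,7S,8S,9S,11E,13R,16R)-9-(acetyloxy)-13-hydroxy-15-oxo-17-nortrinervit-11-en-3-yl propanoate | O=C1[C@@H]2C[C@@H](O)/C(C)=C/C[C@H](OC(C)=O)[C@@H](C)[C@@H]3CC[C@](C)([C@@H](OC(=O)CC)C2)[C@H]13 | intermediate
24 | (1R,3S,4S,7R,8S,9S,11E,13R,16S)-9-(acetyloxy)-13-hydroxytrinervita-11,15(17)-dien-3-yl propanoate | C=C1[C@@H]2C[C@@H](O)/C(C)=C/C[C@H](OC(C)=O)[C@@H](C)[C@@H]3CC[C@](C)([C@@H](OC(=O)CC)C2)[C@H]13 | target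

## Step count and risks

Total step count: 18. Longest linear sequence: 17 (steps 1–11 and 13–18; step 12 is a one-step side branch).

Three steps most likely to fail:

**Step 16 (Stetter macrocyclisation).** Possible failures are homoenolate chemistry of the enal, carbene addition to the enone, oligomers, or the wrong C1 epimer.

**Step 7 (oxidative radical cyclisation).** Possible failures are cation-derived alkene isomers, trapping by solvent, or poor control at C7.

**Step 10 (C8 by asymmetric hydrogenation).** Possible failures are low facial selectivity or a mismatched catalyst. The fallback sets C8 by a stereospecific rearrangement. It sets out from 12: dimethyldioxirane (acetone, 0 °C; A1,3-controlled attack anti to C16) gives the epoxide F1, and catalytic Cr(TPP)OTf (CH2Cl2, rt) triggers a Meinwald rearrangement in which hydride migrates anti to the breaking C–O bond. This delivers the 8S aldehyde directly and comes back to the route at 15, replacing steps 9–11.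

## Further compounds

F1 | step 10 | (1R,3aS,4S,7aR)-3a-methyl-1-[(2S)-2-methyloxiran-2-yl]-7-oxooctahydro-1H-inden-4-yl propanoate | C[C@@]1(CO1)[C@@H]2CC[C@](C)([C@@H](OC(=O)CC)CC3)[C@@H]2C3=O
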